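The 1,3-relationship C(OH)–CH2–C(OH)(N) of the cyclohexene ring (ring D) is traced back to a single bond. In the precursor this ring is a cyclopentene whose amine-bearing carbon and acyl-bearing carbon are joined directly and bridged by the CH2: an aminocyclopropyl ketone inside a [4.3.1]propellane. Single-electron oxidation of the amine under O2 breaks this push–pull central bond. In one operation the CH2 enters the carbocycle (five to six atoms), the piperidinone becomes the azepanone, and both bridgehead hydroxyls appear with the only configuration the bicycle allows. The propellane comes from Simmons–Smith cyclopropanation of a tetracyclic vinylogous amide.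

Key step: step 14

Remark on the chemistry: ring letters are A (five-membered carbocycle, later the fulvene), B (dihydropyran), C (seven-membered carbocycle), D (six-membered carbocycle), E (pyrrolidine), F (azepanone); the CHMe centre next to the ring F ketone is carried as a mixture from step 11 and the base of step 15 is assumed to settle it as the exo-methyl epimer of the target, and the side-chain CH of ring A is left uncontrolled because it ends as an sp2 carbon.

Step 1
Reactants: 1 methyl 4-oxobutanoate; 2 nitromethane
Product: 4 methyl (E)-5-nitropent-4-enoate, via nitro alcohol 3 (not isolated)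
Conditions: Et3N (cat.), THF, 0 °C to rt; then MsCl, Et3N, CH2Cl2, 0 °C
Reagents that add atoms: none
Why: Henry addition of nitromethane to the aldehyde, then mesylation and E1cB elimination, should give the conjugated (E)-nitroalkene.

Step 2
Reactants: 4 methyl (E)-5-nitropent-4-enoate; 5 2,2-dimethyl-1,3-dioxane-4,6-dione
Product: 6 methyl (4S)-4-(2,2-dimethyl-4,6-dioxo-1,3-dioxan-5-yl)-5-nitropentanoate
Conditions: cinchona-alkaloid-derived squaramide (5 mol%, the pseudo-enantiomer that gives the S adduct), CH2Cl2, −20 °C
Reagents that add atoms: none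
Why: Enantioselective organocatalytic Michael addition, in which the squaramide binds the nitro group and the quinuclidine delivers the dioxanedione enolate to one alkene face, should set the (S) CH centre that ends as the ring C/E fusion carbon.

Step 3
Reactants: 6 methyl (4S)-4-(2,2-dimethyl-4,6-dioxo-1,3-dioxan-5-yl)-5-nitropentanoate
Product: 7 (4S)-4-(3-methoxy-3-oxopropyl)-2-oxopyrrolidine-3-carboxylic acid
Conditions: H2 (5 bar), Pd/C, MeOH, rt; then 50 °C
Reagents that add atoms: none
Why: Hydrogenation of the nitro group gives the amine, which opens the activated dioxanedione by 5-exo-trig N-acylation with loss of acetone, far faster than six-ring lactam formation at the methyl ester.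

Step 4
Reactants: 7 (4S)-4-(3-methoxy-3-oxopropyl)-2-oxopyrrolidine-3-carboxylic acid
Product: 8 methyl 3-[(3S)-4-acetyl-5-oxopyrrolidin-3-yl]propanoate
Conditions: MgCl2, Et3N, MeCN, 0 °C; AcCl, 0 °C to rt; then 1 M HCl, 40 °C
Reagents that add atoms: acetyl chloride, CC(=O)Cl
Why: Soft enolisation gives the magnesium-chelated enolate of the malonic half-amide, which is C-acetylated and loses CO2 on acidification (decarboxylative Claisen-type acylation) to give the β-keto lactam.

Step 5
Reactants: 8 methyl 3-[(3S)-4-acetyl-5-oxopyrrolidin-3-yl]propanoate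
Product: 9 methyl 3-[(3S,4S)-4-acetyl-4-methyl-5-oxopyrrolidin-3-yl]propanoate
Conditions: K2CO3, MeI, acetone, rt
Reagents that add atoms: iodomethane, CI
Why: C-alkylation of the β-keto lactam enolate, with iodomethane approaching the ring face anti to the neighbouring propanoate chain, should place the methyl trans and the acetyl cis to that chain at the new quaternary centre.

Step 6
Reactants: 10 3-[(tert-butyldimethylsilyl)oxy]propanal; 11 nitroethane
Product: 13 (E)-tert-butyldimethyl[(4-nitropent-3-en-1-yl)oxy]silane, via nitro alcohol 12 (not isolated)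
Conditions: Et3N (cat.), THF, rt; then MsCl, Et3N, CH2Cl2, −20 °C
Reagents that add atoms: none
Why: Henry addition and dehydration as in step 1 should give the trisubstituted nitroalkene, which serves as a substituted acetonyl cation equivalent.

Step 7
Reactants: 9 methyl 3-[(3S,4S)-4-acetyl-4-methyl-5-oxopyrrolidin-3-yl]propanoate; 13 (E)-tert-butyldimethyl[(4-nitropent-3-en-1-yl)oxy]silane
Product: 15 1,4-diketone methyl 3-[(3S,4S)-4-{3-[2-(tert-butyldimethylsilyloxy)ethyl]-4-oxopentanoyl}-4-methyl-5-oxopyrrolidin-3-yl]propanoate, via lithium nitronate 14 (not isolated)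
Conditions: LiN(SiMe3)2 (2.2 equiv), THF, −78 °C; 13, −78 °C; then KHSO5 (as 2KHSO5·KHSO4·K2SO4), Na2HPO4, MeOH/H2O, 0 °C
Reagents that add atoms: potassium peroxymonosulfate, [K+].OOS(=O)(=O)[O-]
Why: After deprotonation of the lactam N–H, the methyl ketone enolate (more acidic than the ester) adds to the nitroalkene in a Michael reaction and the nitronate is oxidised in the same flask to the ketone (oxidative Nef reaction).

Step 8
Reactants: 15 1,4-diketone
Product: 16 methyl 3-[(3S,4S)-4-{4-[2-(tert-butyldimethylsilyloxy)ethyl]-3-oxocyclopent-1-en-1-yl}-4-methyl-5-oxopyrrolidin-3-yl]propanoate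
Conditions: KOtBu, t-BuOH/THF, 0 °C to rt; aq. NH4Cl
Reagents that add atoms: none
Why: Intramolecular aldol condensation of the 1,4-diketone (5-enolexo-exo-trig attack of the methyl ketone enolate on the ketone next to the quaternary carbon, then dehydration) should give the 3-substituted cyclopent-2-enone that is ring A.

Step 9
Reactants: 16 cyclopentenone lactam
Product: 17 methyl 3-[(3S,4S)-4-{2-bromo-4-[2-(tert-butyldimethylsilyloxy)ethyl]-3-oxocyclopent-1-en-1-yl}-4-methyl-5-oxopyrrolidin-3-yl]propanoate
Conditions: Br2, CH2Cl2, −20 °C; then Et3N, 0 °C to rt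
Reagents that add atoms: bromine, BrBr
Why: Addition of bromine to the enone C=C and base-induced loss of HBr (bromination–dehydrobromination) should place bromine on the α-carbon that later bonds to the enaminone.

Step 10
Reactants: 18 3-methylbut-3-en-2-one
Product: 19 trimethyl[(3-methylbuta-1,3-dien-2-yl)oxy]silane
Conditions: Me3SiOTf, Et3N, Et2O, 0 °C
Reagents that add atoms: trimethylsilyl trifluoromethanesulfonate, C[Si](C)(C)OS(=O)(=O)C(F)(F)F
Why: Silyl enol ether formation can occur only at the methyl group, so a single 2-silyloxydiene should result.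

Step 11
Reactants: 17 bromoenone lactam; 19 trimethyl[(3-methylbuta-1,3-dien-2-yl)oxy]silane
Product: 21 methyl 3-[(1S,2S)-1-{2-bromo-4-[2-(tert-butyldimethylsilyloxy)ethyl]-3-oxocyclopent-1-en-1-yl}-1,6-dimethyl-7-oxo-1,2,3,5,6,7-hexahydroindolizin-2-yl]propanoate, via NH enaminone 20 (not isolated)
Conditions: Tf2O, 2-fluoropyridine, CH2Cl2, −78 to 0 °C; then 19, 0 °C to rt; then K2CO3, MeOH, rt
Reagents that add atoms: none
Why: Electrophilic activation of the secondary lactam as its imidoyl triflate, C-attack by the terminal carbon of the silyl enol ether (amide-to-enaminone coupling) and 6-endo-trig aza-Michael addition of the N–H to the isopropenyl ketone should build the dihydropyridinone, the new CHMe centre forming without control.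

Step 12
Reactants: 21 bicyclic vinylogous amide
Product: 22 tetracyclic dienaminone (cyclopentadiene fused to ring A, to the dihydropyridinone and, through the CMe carbon, to ring E)
Conditions: Pd(OAc)2 (10 mol%), P(o-tol)3, Et3N, DMF, 100 °C
Reagents that add atoms: none
Why: Oxidative addition of palladium into the vinyl bromide and intramolecular alkenylation of the nucleophilic α-carbon of the vinylogous amide (Heck-type 5-endo closure, as in enaminone-to-carbazolone cyclisations) should close the cyclopentadiene.

Step 13
Reactants: 22 tetracyclic dienaminone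
Product: 23 [4.3.1]propellane aminocyclopropyl ketone (CH2 across the former enaminone C=C, cis to the angular methyl)
Conditions: Et2Zn, CF3CO2H, CH2I2, CH2Cl2, 0 °C to rt; pyridine quench; filtration through basic Al2O3
Reagents that add atoms: diiodomethane, ICI
Why: Simmons–Smith-type methylene transfer from the electrophilic zinc carbenoid to the most electron-rich (enamine-type) C=C should occur on the face of the angular methyl, because only a cis-fused five/five junction is possible, and this fixes both cyclopropane carbons.

Step 14
Reactants: 23 [4.3.1]propellane aminocyclopropyl ketone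
Product: 25 ring-expanded diol (cyclohexene ring D with C(OH)–CH2–C(OH)N, azepanone ring F), via hydroperoxide 24 (not isolated)
Conditions: Ru(bpy)3(PF6)2 (1 mol%), O2 (1 atm), MeCN/H2O, blue LEDs, rt; then Me2S
Reagents that add atoms: dioxygen, O=O; water, O
Why: Proposed new method: the excited photocatalyst oxidises the tertiary cyclopropylamine nitrogen to an aminium radical cation whose central C–C bond (amino donor on one carbon, acyl and allyl stabilisation on the other) cleaves with release of cyclopropane and propellane strain, giving a bridgehead iminium ion and a tertiary α-keto allylic radical that O2 traps; the peroxyl radical cannot close onto the iminium carbon, because a two-atom peroxide bridge across these bridgeheads would be prohibitively strained, so it is reduced to the hydroperoxide while water adds to the iminium ion, and Me2S then gives the diol. The closest known reaction type is the aerobic photoredox or anodic ring opening of bicyclic aminocyclopropanes, which ends at 3-amino-1,2-dioxolanes, together with the retro-Mannich opening of β-aminocyclopropyl ketones. No ring is closed by bond formation: cleavage of the bond shared by three rings turns the cyclopentene into the cyclohexene (one-carbon ring expansion, the cyclopropane CH2 becoming a ring member) and the piperidinone into the azepanone. Both new stereocentres are bridgeheads of the resulting bicyclo[4.3.1] skeleton, so each oxygen can only take the outward position, which places the carbinolamine OH cis to the angular methyl and the ketol OH on the same face, as in the target. The step needs cleavage of the acyl-substituted bond and not of the bond to the CH2, which the captodative stabilisation of the ring-opened radical cation should secure, and oxidation of the amine in preference to the enone, which the low oxidation potential of the trialkylamine should secure.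

Step 15
Reactants: 25 ring-expanded diol
Product: 27 hexacyclic dienone (keto tautomer of the hydroxyfulvene, rings B and C closed), via triketone 26 (not isolated)
Conditions: KOtBu (4 equiv), THF, 0 °C to rt; then HCl, MeOH, 0 °C to rt
Reagents that add atoms: none
Why: Vinylogous Dieckmann condensation, in which the extended enolate of ring A is acylated at its γ-carbon by the ester, should close ring C, driven by the stabilised hydroxyfulvene anion, while the base equilibrates the CHMe centre to the exo-methyl epimer; acid then removes the silyl ether and the freed alcohol cyclodehydrates onto the new ketone to give the six-ring enol ether (ring B).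

Step 16
Reactants: 27 hexacyclic dienone
Product: 28 CNP0309418.1 (target)
Conditions: Ac2O, Et3N, CH2Cl2, 0 °C
Reagents that add atoms: acetic anhydride, CC(=O)OC(C)=O
Why: The acidic α-proton of the dienone gives a fulvenolate that should be O-acetylated (enol acetate formation), while the two tertiary alcohols should not react without an acyl-transfer catalyst.

Compound list
1 | methyl 4-oxobutanoate | COC(=O)CCC=O | starting material
2 | nitromethane | C[N+](=O)[O-] | starting material
3 | methyl 4-hydroxy-5-nitropentanoate (racemic) | COC(=O)CCC(O)C[N+](=O)[O-] | intermediate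
4 | methyl (E)-5-nitropent-4-enoate | COC(=O)CC/C=C/[N+](=O)[O-] | intermediate
5 | 2,2-dimethyl-1,3-dioxane-4,6-dione | CC1(C)OC(=O)CC(=O)O1 | starting material
6 | methyl (4S)-4-(2,2-dimethyl-4,6-dioxo-1,3-dioxan-5-yl)-5-nitropentanoate | CC1(C)OC(=O)C(C(=O)O1)[C@H](CCC(=O)OC)C[N+](=O)[O-] | intermediate
7 | (4S)-4-(3-methoxy-3-oxopropyl)-2-oxopyrrolidine-3-carboxylic acid (C3 epimerisable, trans expected) | O=C1NC[C@@H](CCC(=O)OC)C1C(=O)O | intermediate
8 | methyl 3-[(3S)-4-acetyl-5-oxopyrrolidin-3-yl]propanoate (acetyl-bearing carbon epimerisable) | O=C1NC[C@@H](CCC(=O)OC)C1C(C)=O | intermediate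
9 | methyl 3-[(3S,4S)-4-acetyl-4-methyl-5-oxopyrrolidin-3-yl]propanoate (methyl trans to the chain) | O=C1NC[C@@H](CCC(=O)OC)[C@@]1(C)C(C)=O | intermediate
10 | 3-[(tert-butyldimethylsilyl)oxy]propanal | O=CCCO[Si](C)(C)C(C)(C)C | starting material
11 | nitroethane | CC[N+](=O)[O-] | starting material
12 | 5-[(tert-butyldimethylsilyl)oxy]-2-nitropentan-3-ol (diastereomers) | CC(C(O)CCO[Si](C)(C)C(C)(C)C)[N+](=O)[O-] | intermediate
13 | (E)-tert-butyldimethyl[(4-nitropent-3-en-1-yl)oxy]silane | C/C(=C\CCO[Si](C)(C)C(C)(C)C)[N+](=O)[O-] | intermediate
14 | lithium nitronate of the Michael adduct of 9 and 13 (drawn with N–H) | O=C1NC[C@@H](CCC(=O)OC)[C@@]1(C)C(=O)CC(CCO[Si](C)(C)C(C)(C)C)C(C)=[N+]([O-])[O-].[Li+] | intermediate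
15 | methyl 3-[(3S,4S)-4-{3-[2-(tert-butyldimethylsilyloxy)ethyl]-4-oxopentanoyl}-4-methyl-5-oxopyrrolidin-3-yl]propanoate (side-chain CH epimers) | O=C1NC[C@@H](CCC(=O)OC)[C@@]1(C)C(=O)CC(CCO[Si](C)(C)C(C)(C)C)C(C)=O | intermediate
16 | methyl 3-[(3S,4S)-4-{4-[2-(tert-butyldimethylsilyloxy)ethyl]-3-oxocyclopent-1-en-1-yl}-4-methyl-5-oxopyrrolidin-3-yl]propanoate | O=C1NC[C@@H](CCC(=O)OC)[C@@]1(C)C1=CC(=O)C(CCO[Si](C)(C)C(C)(C)C)C1 | intermediate
17 | methyl 3-[(3S,4S)-4-{2-bromo-4-[2-(tert-butyldimethylsilyloxy)ethyl]-3-oxocyclopent-1-en-1-yl}-4-methyl-5-oxopyrrolidin-3-yl]propanoate | O=C1NC[C@@H](CCC(=O)OC)[C@@]1(C)C1=C(Br)C(=O)C(CCO[Si](C)(C)C(C)(C)C)C1 | intermediate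
18 | 3-methylbut-3-en-2-one | CC(=O)C(C)=C | starting material
19 | trimethyl[(3-methylbuta-1,3-dien-2-yl)oxy]silane | C=C(C)C(=C)O[Si](C)(C)C | intermediate
20 | (Z)-NH enaminone: 17 with the lactam C=O replaced by C=CH–C(=O)–C(CH3)=CH2 | C=C(C)C(=O)/C=C1\NC[C@@H](CCC(=O)OC)[C@@]1(C)C1=C(Br)C(=O)C(CCO[Si](C)(C)C(C)(C)C)C1 | intermediate
21 | methyl 3-[(1S,2S)-1-{2-bromo-4-[2-(tert-butyldimethylsilyloxy)ethyl]-3-oxocyclopent-1-en-1-yl}-1,6-dimethyl-7-oxo-1,2,3,5,6,7-hexahydroindolizin-2-yl]propanoate (C6 epimers) | O=C1C(C)CN2C[C@@H](CCC(=O)OC)[C@](C)(C2=C1)C1=C(Br)C(=O)C(CCO[Si](C)(C)C(C)(C)C)C1 | intermediate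
22 | tetracyclic dienaminone: 21 with the brominated carbon bonded to C8 of the indolizinone in place of Br and H (cyclopentadiene) | O=C1C(C)CN2C[C@@H](CCC(=O)OC)[C@]3(C)C2=C1C1=C3CC(CCO[Si](C)(C)C(C)(C)C)C1=O | intermediate
23 | [4.3.1]propellane: 22 with CH2 added across the N–C=C bond, cis to the angular methyl | O=C1C(C)CN2C[C@@H](CCC(=O)OC)[C@]3(C)[C@]24C[C@]14C1=C3CC(CCO[Si](C)(C)C(C)(C)C)C1=O | intermediate
24 | ring-expanded hydroperoxide: central propellane bond cleaved, OOH on the acyl-bearing bridgehead, OH on the N-bearing bridgehead | O=C1C(C)CN2C[C@@H](CCC(=O)OC)[C@]3(C)[C@@]2(O)C[C@@]1(OO)C1=C3CC(CCO[Si](C)(C)C(C)(C)C)C1=O | intermediate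
25 | ring-expanded diol: as 24 with OH in place of OOH | O=C1C(C)CN2C[C@@H](CCC(=O)OC)[C@]3(C)[C@@]2(O)C[C@@]1(O)C1=C3CC(CCO[Si](C)(C)C(C)(C)C)C1=O | intermediate
26 | triketone with ring C closed (keto tautomer drawn, exo-methyl at the CHMe centre) | O=C1C(CCO[Si](C)(C)C(C)(C)C)C2C(=O)CC[C@@H]3CN4C[C@@H](C)C(=O)[C@@]5(O)C[C@]4(O)[C@]3(C)C2=C15 | intermediate
27 | hexacyclic dienone: target without the acetyl group, drawn as the keto tautomer of the hydroxyfulvene | O=C1C2CCOC3=C2C2=C1[C@]1(O)C[C@@]4(O)N(C[C@@H](CC3)[C@@]24C)C[C@@H](C)C1=O | intermediate
28 | CNP0309418.1, the fulvene enol acetate | CC(=O)OC1=C2CCOC3=C2C2=C1[C@]1(O)C[C@@]4(O)N(C[C@@H](CC3)[C@@]24C)C[C@@H](C)C1=O | target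

Total step count: 16. Longest linear sequence: 14 steps (steps 1–5, 7–9 and 11–16; steps 6 and 10 are side branches).

Steps most likely to fail

Step 14 (Proposed new method). The ring opening may take the wrong course: cleavage of the bond to the CH2, hydrolytic opening with protonation at carbon before oxygen is taken up, or further oxidation of the amine. The fallback uses known chemistry; it sets out from 23 and comes back to the route at 25. Me3SiOTf (1.1 equiv, CH2Cl2, −78 °C) silylates the ketone oxygen and so drives heterolysis of the donor–acceptor cyclopropane bond, giving the silyl enol ether iminium triflate F1, in which the enol ether is formed regiospecifically and the nitrogen is masked as the iminium ion. Dimethyldioxirane in acetone then oxidises the enol ether (Rubottom oxidation), and aqueous NaHCO3 hydrates the iminium ion and removes the silyl group to give 25.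

Step 13. Methylene transfer to the hindered, push–pull tetrasubstituted alkene may be too slow, or zinc salts may open the product during work-up. The fallback sets out from 22 and comes back at 23. Dichlorocarbene, generated under neutral conditions from Cl3CCO2Na (DME, 80 °C), is a far stronger electrophile for tetrasubstituted electron-rich alkenes and should give the dichloropropellane F2; its ionisation to an allyl cation is blocked, since that would put a planar carbon in the one-atom bridge. Bu3SnH with AIBN (toluene, 80 °C) then removes both chlorines by radical reduction to give 23.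

Step 12. Carbon–carbon bond formation in the 5-endo mode may lose out to protodebromination or decomposition of the vinylpalladium species. The fallback sets out from 21 and comes back at 22. N-Iodosuccinimide (CH2Cl2, 0 °C) iodinates the nucleophilic α-carbon of the vinylogous amide to give the iodo-enaminone bromoenone F3, and Pd(PPh3)4 with Me3SnSnMe3 (dioxane, 100 °C) joins the two vinyl halides by intramolecular Stille–Kelly coupling to give 22.

Further compounds
F1 | step 14 | silyl enol ether iminium triflate from ring opening of 23 | C[Si](C)(C)OC1=C2CC3=[N+](CC1C)C[C@@H](CCC(=O)OC)[C@@]3(C)C1=C2C(=O)C(CCO[Si](C)(C)C(C)(C)C)C1.[O-]S(=O)(=O)C(F)(F)F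
F2 | step 13 | dichloropropellane (23 with CCl2 in place of the cyclopropane CH2) | O=C1C(C)CN2C[C@@H](CCC(=O)OC)[C@]3(C)[C@]24C(Cl)(Cl)[C@]14C1=C3CC(CCO[Si](C)(C)C(C)(C)C)C1=O
F3 | step 12 | 21 iodinated at C8 of the indolizinone | O=C1C(C)CN2C[C@@H](CCC(=O)OC)[C@](C)(C2=C1I)C1=C(Br)C(=O)C(CCO[Si](C)(C)C(C)(C)C)C1
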